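## Structural features

The target is a sesquiterpenoid diester on a tricyclo[5.4.0.0(2,8)]undecane (longipinane-type) skeleton; the core carbons are numbered C1 to C11 along the chain C1H(O-tiglate), C2H2, C3H(O-isovalerate), C4(CH3)2, C5H, C6H, C7(=O), C8H=, C9(CH3)=, C10H, C11(CH3), with the ring bonds C5–C10, C6–C11 and C11–C1. Its centre is the cyclobutane C5–C6–C11–C10: C6 and C10 are tied on one face by the enone unit C7–C8–C9 (a bicyclo[3.1.1]hept-3-en-2-one), and C5 and C11 are tied on the opposite face by the chain C4–C3–C2–C1 (a bicyclo[4.1.1]octane whose seven-membered ring carries both esters). The four ring-fusion centres C5, C6, C11 and C10 are contiguous and flanked by the quaternary carbons C4 and C11; the cage fixes their relative configuration once the C11 methyl lies on the face of the enone bridge, and the carbinol centres C1 (R) and C3 (R) are anti across C2. The fragile elements are the four-membered ring, whose carbon C6 is α and whose carbon C10 is γ to the C7 carbonyl, so that an oxygen function at C5 invites retro-Claisen or retro-aldol opening, the tiglate as a Michael acceptor, and two esters on neopentyl-type secondary carbons that must be told apart. The real difficulties are the doubly 1,3-bridged cyclobutane with its quaternary C11 and the absolute configuration: the cage is nearly mirror-symmetric through C5, C8 and C11, its handedness lies only in which end of the three-carbon bridge is the carbonyl, and C1 and C3 receive almost no bias from it. The key step uses this near-symmetry: with C5 written as a carbonyl, the four-membered ring is a 3,3-disubstituted cyclobutanone whose enantiotopic α-carbons C6 and C10 can be spanned by the four-carbon unit C7–C8–C9(–CH3) of a but-2-ynoyl group, C6–C7 by acylation and C9–C10 by conjugate addition.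

## Logic of the disconnections

**31 ⇒ 29 + 30.** Cut: the O–acyl bond at C3. The two esters are best introduced one at a time, and the isovalerate can go on last because C3 then carries the only free hydroxyl. Gain: an acid chloride and a mono-ester, no change at any stereocentre. Demand: acylation of a hindered secondary alcohol without acyl migration from O1 and without touching the tiglate.

**29 ⇒ 26 + 27 (through 28).** Cut: the O1–acyl bond and the C3–H bond together. In the forward direction one reaction moves the acyl carbon of 27 onto O1 and its aldehyde hydrogen onto C3, which differentiates the two oxygens and sets C3 anti to C1 in the same event. Gain: one stereocentre and one ester fewer. Demand: the hemiacetal of an enal must form and deliver hydride inside the seven-membered ring.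

**26 ⇒ 25 ⇒ 24 ⇒ 23.** No skeletal bond is cut; O1–H is exchanged for O1–Si and C5–H for C5–OH. A hydroxyl at C5 turns C4–C5 into an aldol bond. Gain: the next cut becomes a carbonyl addition. Demand: deoxygenation of a tertiary cyclobutanol that can neither eliminate (C4 quaternary, C6 and C10 bridgeheads) nor ionise, so a radical method is required; because this oxygen is β to two carbonyl groups, it must not be left as a basic alkoxide.

**23 ⇒ 21 (through 22).** Cut: C4–C5. The C5 ketone is the handle left by the key step, and C4 is α to the C3 carbonyl. Gain: the seven-membered ring opens and the problem falls back to a bicycle with a side chain. Demand: the enolate must be formed at C4 and not at C2, which is why C4 is carried as the α-carbon of a terminal enone and the enolate is made by conjugate hydride delivery; the tether allows attack on C5 only from the side-chain face, so C5 needs no further control.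

**21 ⇒ 20 ⇒ 17 + 18 (through 19).** Cut: C1–C2, after removal of the silyl group. This is the aldol bond between a methyl ketone and a non-enolisable aldehyde on the quaternary C11. Gain: the whole C2–C4 unit comes from one commercial ketone. Demand: C1 must be set by the reagent, because C6 and C10, the two carbons that flank C11, differ only at a distance.

**17 ⇒ 16.** No bond is cut; the C1 aldehyde is written as its dioxolane. An alkoxycarbonyl group on C11 would be the obvious way to carry C1, but it was rejected for two reasons. It is a planar group that by conformational energies is smaller than methyl, so it cannot be relied on to keep the new bridge off its own face. It would also have to be reduced to the aldehyde in the presence of a cyclobutanone and an enone. The acetal is branched at the carbon bound to C11 and already at the aldehyde oxidation level. Demand: acetal hydrolysis mild enough for the strained β-diketone.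

**16 ⇒ 11 + 13 (through 14 and 15).** Cut: C6–C7 and C9–C10. This removes the entire enone ring and all three cage stereocentres at once and leads back to an achiral cyclobutanone derivative and a four-carbon acyl unit that already holds the C9 methyl. Demand: C-acylation at one of two enantiotopic α-carbons, closure of the second bond on the same face (the face of the C11 methyl), and 6-endo-dig regiochemistry on the ynone.

**11 ⇒ 9 + 10 and 13 ⇒ 12.** Cut: the C5–N bond and the C–Cl bond. Gain: the chiral information is a commercial, recoverable amine; 13 is one step from its acid. Demand: enamine formation from a strained ketone with a hindered amine, without disturbing the acetal.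

**9 ⇒ 8 ⇒ 6 + 7 ⇒ 4 ⇒ 1 + 2.** Cut: C5=O back to C5=CH2, the acetal C–O bonds, the aldehyde back to the nitrile, and the C11–CH3 bond. The exocyclic methylene is a ketone surrogate that is unmasked oxidatively, orthogonal to the acid-labile acetal, which a ketal would not be. Gain: a commercial four-membered ring that already carries C5 and C1 in differentiated form. Demand: nothing beyond routine nitrile alkylation, partial reduction, acetalisation and alkene cleavage.

## Other disconnections considered

**Alternative 1:** The cut is C10–C11 (with the C11–CH3 bond added afterwards), taking the bicyclo[3.1.1] unit back to a fused six/seven bicycle that holds a C5=C10 alkene and a diazo group on C11 beside a C1 ketone. In the forward step Rh2(O2CCPh3)4 would generate the C11 carbene, which adds across C5=C10 to give A1. A1 is a bicyclo[1.1.0]butane (C5, C6, C10, C11) whose wing carbons are tied by C7–C9 and whose central bond C5–C11 is spanned by C1–C4. Reductive cleavage of that central bond next to the ketone and trapping of the C11 enolate with iodomethane would then unveil the cyclobutane and the C11 methyl.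
- In its favour: both bridges and the cage arise in one event from an unstrained precursor. The methyl group can enter C11 only on the open face, so the relationship that the chosen plan must secure by size difference is secured by geometry; on this point the alternative is better. Intramolecular carbene addition giving bicyclobutanes is an established reaction class, so its key step also stands on firmer precedent than the enamine annulation.
- Against it: A1 is a propellane-like, doubly bridged bicyclobutane with inverted carbons, and C–H insertion or Wolff rearrangement of the carbene would compete with its formation. The reducing conditions for the central bond would also attack the C2=C3 enone. Oxygenation of C3, stereocontrolled reduction at C1, removal of the C7 ketal and dehydrogenation to C8=C9 all remain.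
- Comparison: the alternative forms more of the skeleton per step and controls C11 better, but it needs a longer chiral precursor and a heavier sequence of functional-group changes afterwards, so the chosen plan should be shorter.

**Alternative 2:** The cut is C5–C10 and C6–C7, made after a 1,2-shift retron that moves C11 from C6 back to C7. In the forward step, heating a triene would give A2; in this triene a 5,5-disubstituted silyloxycyclopentadiene (C7 to C11) carries on C11 the chain C1–C4 ending in the (E)-alkenylboronate C5=C6. Oxidation of the C–B bond, sulfonylation and a semipinacol shift of C11 from C7 to C6, pushed by the C7 silyloxy group, would contract the norbornene to the bicyclo[3.1.1]heptenone with the enone in place.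
- In its favour: the intramolecular Diels–Alder reaction is dependable, and the tether decides the diene face and the regiochemistry, so C5, C10 and C11 are enforced and not negotiated by sterics (better than the chosen plan). The quaternary C11 blocks 1,5-hydrogen shifts of the diene. The C1 and C3 oxygen functions ride through already differentiated, so the end game is short and never passes through a β-hydroxy ketone at C5 (also better).
- Against it: the dienophile is unactivated and the tether closes a seven-membered ring, so high temperature is needed in the presence of a silyl dienol ether. The boronate must end up endo so that the C7–C11 bond and not another bond migrates. The linear precursor already holds C1, C3 and a quaternary C11 on a cyclopentadiene, all of which must be made enantioselectively.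
- Comparison: on mechanism and precedent the alternative is the stronger at its key step. On step economy the chosen plan reaches its key step in five steps from achiral materials and buys its chirality with a recoverable amine, whereas the alternative needs a long linear sequence first.

**Alternative 3:** The cut is C5–C10 and C6–C11, the [2+2] retron of the cyclobutanone. In the forward step Et3N in hot toluene would turn an acid chloride into the alkylketene C5=C6, which adds across the trisubstituted C10=C11 alkene three atoms away to give A3. The bridged regiochemistry is favoured because C11 is the more substituted alkene carbon. The C9 methyl stereocentre on the tether steers the face and is erased later by dehydrogenation to C8=C9.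
- In its favour: this is a known reaction class for this ring system (better precedent). Suprafacial addition transfers the alkene geometry to C11, so the methyl/side-chain relationship is stereospecific (better). C7 stays a ketal during the C4–C5 closure and the C5 deoxygenation, so there is no strained β-diketone and far less risk of fragmentation (better). The side chain with its C1 stereocentre is already attached.
- Against it: the precursor needs a geometrically pure trisubstituted alkene and two remote stereocentres (C1 and C9) set independently. Ketene dimerisation and the fused regioisomer compete, and facial control by one methyl group on the tether is not assured. After the cycloaddition the same aldol closure, deoxygenation and ester end game are still required, plus ketal removal and dehydrogenation.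
- Comparison: the end game is equal and the intermediates are easier to handle, but the sequence is longer and relies on more acyclic stereocontrol. The chosen plan is shorter and more convergent but rests on an untested step.

Key step: step 7

Assumption (enamine): an electrophile is taken to attack an enamine carbon on the face away from the methyl group of the neighbouring pyrrolidine carbon; with C-acylation as the first bond-forming event this calls for the (2S,5S)-amine.
Assumption (aldol): the methyl-ketone enolate made with (−)-Ipc2BCl is taken to add to the re face of an aldehyde; if the sense proved opposite, (+)-Ipc2BCl would be used with no other change.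

## Route

Step 1
Reactants: 1 3-methylidenecyclobutane-1-carbonitrile; 2 iodomethane
Product: 4 1-methyl-3-methylidenecyclobutane-1-carbonitrile, via lithiated nitrile 3 (not isolated)
Conditions: LiN(iPr)2, THF, −78 °C; then MeI, −78 → 0 °C
Reagents that add atoms: iodomethane (2), CI
Why: Deprotonation α to the nitrile gives a tertiary nitrile-stabilised anion that is C-methylated (nitrile alkylation); the ring carbon becomes the future quaternary C11, and no stereocentre arises because the ring keeps its mirror plane.

Step 2
Reactants: 4 1-methyl-3-methylidenecyclobutane-1-carbonitrile
Product: 6 1-methyl-3-methylidenecyclobutane-1-carbaldehyde, via N-aluminated aldimine 5 (not isolated)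
Conditions: iBu2AlH, CH2Cl2, −78 °C; then 1 M aq. HCl, 0 °C
Reagents that add atoms: water, O
Why: Partial reduction of a nitrile: one hydride is taken up and the N-aluminated imine persists until cold hydrolysis, so over-reduction is avoided; the α-quaternary aldehyde cannot enolise and is carried on as a solution because it is volatile.

Step 3
Reactants: 6 1-methyl-3-methylidenecyclobutane-1-carbaldehyde; 7 ethane-1,2-diol
Product: 8 2-(1-methyl-3-methylidenecyclobutyl)-1,3-dioxolane
Conditions: PPTS (cat.), benzene, reflux, Dean–Stark
Reagents that add atoms: ethane-1,2-diol (7), OCCO
Why: Acid-catalysed acetalisation with azeotropic removal of water; the weak acid does not isomerise the exocyclic alkene. The dioxolane keeps C1 at the aldehyde oxidation level and is a branched sp3 group clearly larger than the methyl on the same carbon, which the face selection of step 7 needs.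

Step 4
Reactants: 8 2-(1-methyl-3-methylidenecyclobutyl)-1,3-dioxolane
Product: 9 3-(1,3-dioxolan-2-yl)-3-methylcyclobutan-1-one
Conditions: K2OsO4·2H2O (2 mol%), NaIO4, 2,6-lutidine, dioxane–H2O (3:1), rt
Reagents that add atoms: sodium periodate, [Na+].[O-]I(=O)(=O)=O
Why: Lemieux–Johnson cleavage (catalytic dihydroxylation, then periodate cleavage of the diol) converts the 1,1-disubstituted alkene into the cyclobutanone, and the buffered medium leaves the acetal intact. The product is achiral, with enantiotopic α-methylene groups C6 and C10.

Step 5
Reactants: 9 3-(1,3-dioxolan-2-yl)-3-methylcyclobutan-1-one; 10 (2S,5S)-2,5-dimethylpyrrolidine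
Product: 11 (2S,5S)-1-[3-(1,3-dioxolan-2-yl)-3-methylcyclobut-1-en-1-yl]-2,5-dimethylpyrrolidine
Conditions: TsOH·H2O (2 mol%), 4 Å MS, benzene, 60 °C; filtered and concentrated under argon, used crude
Reagents that add atoms: (2S,5S)-2,5-dimethylpyrrolidine (10), C[C@H]1CC[C@H](C)N1
Why: Condensation of a secondary amine with the strained, electrophilic cyclobutanone with removal of water (enamine formation); the anhydrous medium spares the acetal. The two double-bond isomers (towards C6 or towards C10) interconvert through the iminium ion, so no selection is needed here.

Step 6
Reactants: 12 but-2-ynoic acid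
Product: 13 but-2-ynoyl chloride
Conditions: (COCl)2, DMF (cat.), CH2Cl2, 0 °C → rt; used as a solution
Reagents that add atoms: oxalyl chloride, ClC(=O)C(=O)Cl
Why: Acid chloride formation through the chloroiminium species made from DMF; only gases are lost, and the volatile, moisture-sensitive product is used directly.

Step 7
Reactants: 11 (2S,5S)-1-[3-(1,3-dioxolan-2-yl)-3-methylcyclobut-1-en-1-yl]-2,5-dimethylpyrrolidine; 13 but-2-ynoyl chloride
Product: 16 (1R,5R,7R)-7-(1,3-dioxolan-2-yl)-4,7-dimethylbicyclo[3.1.1]hept-3-ene-2,6-dione, via C6-acylated enaminone 14 (not isolated), via bridged iminium chloride 15 (not isolated)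
Conditions: iPr2NEt, CH2Cl2, −78 → 0 °C; then PivOH (20 mol%), MeCN, 60 °C; then aq. AcOH/NaOAc (pH 5), rt
Reagents that add atoms: but-2-ynoyl chloride (13), CC#CC(=O)Cl; water, O
Why: Proposed new method: the enamine carbon is C-acylated by the acid chloride (Stork acylation; the hindered nitrogen disfavours N-acylation) and loses a proton to give the push–pull enaminone 14, and acid-catalysed tautomerisation through the iminium ion then moves the enamine double bond to C5=C10. C10 adds to the ynone β-carbon C9 in a conjugate addition (a β-chloroenone formed by HCl addition would close by addition–elimination to the same product), C8 is protonated, and the bridged iminium ion 15 is hydrolysed with release of the amine 10. The closest known reactions are the α,α′-annulation of cyclic ketone enamines with acryloyl chloride, which gives bridged bicyclic 1,3-diketones, and the conjugate addition of enamines to ynones; new here are the cyclobutanone enamine, the alkyne acceptor and the bicyclo[3.1.1] product. The one ring that closes is the six-membered enone ring C6–C7–C8–C9–C10–C5, formed 6-endo-dig with both alkyne carbons in the ring; the 5-exo-dig alternative would attack the α-carbon of the ynone and give a bicyclo[2.1.1]hexane, so it is disfavoured electronically and by strain. C6 and C10 are set as a pair, because a three-atom bridge spans the 1,3-positions of a cyclobutane only cis, and their absolute sense is decided by which enantiotopic α-carbon is acylated: the pyrrolidine methyl next to the enamine carbon blocks one face, the dioxolanyl group on C11 blocks the other, and only at C6 do both direct the acid chloride to the same face. C11 is set by the face on which the bridge closes: the C6 epimers of the acylated intermediate interconvert through 14, and closure should occur on the face of the C11 methyl because the branched acetal cannot sit over the forming ring (Curtin–Hammett control). The step therefore needs C- over N-acylation, C6 over C10, the methyl face over the acetal face and 6-endo over 5-exo closure; these are secured by the hindered C2-symmetric amine, by its match with the acetal, by the size difference at C11 and by the polarity of the ynone.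

Step 8
Reactants: 16 (1R,5R,7R)-7-(1,3-dioxolan-2-yl)-4,7-dimethylbicyclo[3.1.1]hept-3-ene-2,6-dione
Product: 17 (1R,5R,7R)-4,7-dimethyl-2,6-dioxobicyclo[3.1.1]hept-3-ene-7-carbaldehyde
Conditions: TsOH·H2O (cat.), acetone–H2O (10:1), 40 °C
Reagents that add atoms: water, O
Why: Acid-catalysed acetal hydrolysis; weak acid and little water are used because the non-enolisable β-diketone is opened by nucleophiles, whereas the bridgehead centres cannot epimerise.

Step 9
Reactants: 17 (1R,5R,7R)-4,7-dimethyl-2,6-dioxobicyclo[3.1.1]hept-3-ene-7-carbaldehyde; 18 3-methylbut-3-en-2-one
Product: 20 7-[(1R)-1-hydroxy-4-methyl-3-oxopent-4-en-1-yl]-4,7-dimethylbicyclo[3.1.1]hept-3-ene-2,6-dione (cage as in 16), via boron enolate 19 (not isolated)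
Conditions: (−)-Ipc2BCl, Et3N, Et2O, 0 °C (with 18); then 17, −78 → −20 °C; pH 7 buffer work-up, no peroxide
Reagents that add atoms: 3-methylbut-3-en-2-one (18), CC(=C)C(C)=O
Why: Boron aldol of a methyl ketone through its chiral diisopinocampheylboron enolate; the non-enolisable aldehyde reacts in preference to the hindered ketones. The bicyclic core gives almost no facial bias at C1, so C1 is set by the reagent: re-face attack gives the (1R)-alcohol, and the (1S)-epimer is a diastereomer that should be separable by chromatography. Peroxide is avoided in the work-up because cyclobutanones undergo Baeyer–Villiger oxidation.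

Step 10
Reactants: 20 7-[(1R)-1-hydroxy-4-methyl-3-oxopent-4-en-1-yl]-4,7-dimethylbicyclo[3.1.1]hept-3-ene-2,6-dione
Product: 21 triethylsilyl ether of 20 at O1
Conditions: TESOTf, 2,6-lutidine, CH2Cl2, −78 °C
Reagents that add atoms: triethylsilyl trifluoromethanesulfonate, CC[Si](CC)(CC)OS(=O)(=O)C(F)(F)F
Why: Silylation of the hindered secondary alcohol with a silyl triflate; the ether prevents oxa-Michael closure onto the terminal enone, keeps O1 out of steps 11 to 13 and is removable later under weakly acidic conditions.

Step 11
Reactants: 21 triethylsilyl ether of 20 at O1
Product: 23 tricyclic C5 alcohol (C1–C11 numbering: (1R)-1-triethylsilyloxy; 3-oxo; 4,4-dimethyl; 5-hydroxy on the face of the enone bridge; 7-oxo-8-ene; 9,11-dimethyl), via copper enolate 22 (not isolated)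
Conditions: [(Ph3P)CuH]6 (0.2 equiv, 1.2 hydride equiv), toluene, −40 → 0 °C; aq. NH4Cl
Reagents that add atoms: none
Why: Conjugate hydride transfer from the copper hydride to the unhindered terminal enone gives the C3–C4 enolate regiospecifically, and this adds to the strained C5 ketone (reductive aldol cyclisation); the β,β-disubstituted ring enone and the ketones react much more slowly with this reagent. C4 can reach C5 only from the cyclobutane face that carries the side chain, so the new centre (hydroxyl towards the enone bridge) is fixed by the tether, and because C5 and C11 are 1,3-related across the four-membered ring the closure is geometrically like a six-membered one. The cold quench limits retro-aldol opening of the aldolate.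

Step 12
Reactants: 23 tricyclic C5 alcohol
Product: 24 C5 methyl oxalate of 23
Conditions: MeO2CCOCl, DMAP, CH2Cl2, 0 °C → rt
Reagents that add atoms: methyl chlorooxoacetate, COC(=O)C(=O)Cl
Why: Acylation of the tertiary alcohol with a very reactive oxalyl monochloride under nucleophilic catalysis; elimination is impossible (C4 is quaternary, C6 and C10 are bridgeheads), so the ester is stable.

Step 13
Reactants: 24 C5 methyl oxalate of 23
Product: 25 C5-deoxygenated tricycle ((1R)-1-triethylsilyloxy; 3-oxo; C5–H on the face of the enone bridge; cage as in 31)
Conditions: Bu3SnH (slow addition), AIBN (cat.), toluene, 110 °C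
Reagents that add atoms: none
Why: Radical chain deoxygenation of a tertiary methyl oxalate (Barton–McCombie type): the tin radical adds to the oxalate, C5–O cleavage gives the tertiary cyclobutyl radical, and this takes hydrogen from Bu3SnH. The radical is held pyramidal by the cage and is bound to C4 on one face, so hydrogen can arrive only on the face of the enone bridge, which is the target configuration at C5; opening of a cyclobutyl radical is slow because the ring bonds lie orthogonal to the singly occupied orbital.

Step 14
Reactants: 25 C5-deoxygenated tricycle
Product: 26 β-hydroxy ketone ((1R)-1-hydroxy; 3-oxo; cage as in 31)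
Conditions: HF·pyridine, pyridine–THF, 0 °C
Reagents that add atoms: none
Why: Cleavage of the triethylsilyl ether by buffered hydrogen fluoride; basic fluoride sources are avoided to prevent retro-aldol cleavage of the β-hydroxy ketone.

Step 15
Reactants: 26 β-hydroxy ketone; 27 (E)-2-methylbut-2-enal
Product: 29 (1R,3R)-3-hydroxy 1-tiglate (O1 (E)-2-methylbut-2-enoate; free C3 hydroxyl trans to O1 on the ring), via samarium-bound hemiacetal 28 (not isolated)
Conditions: SmI2 (30 mol%), 27 (6 equiv), THF, −10 °C
Reagents that add atoms: (E)-2-methylbut-2-enal (27), C/C=C(\C)C=O
Why: Evans–Tishchenko reaction: O1 and the aldehyde form a samarium-bound hemiacetal whose hydrogen is delivered intramolecularly to the C3 ketone through a six-membered chelate, so the acyl group ends on O1 and the new C3 hydroxyl is anti (trans on the ring) to O1, that is (3R). Only the C3 ketone has a β-hydroxyl, so the ring enone is untouched, the two oxygens are differentiated without protecting groups, and the (E)-geometry of the acyl unit is carried over from the aldehyde.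

Step 16
Reactants: 29 (1R,3R)-3-hydroxy 1-tiglate; 30 3-methylbutanoyl chloride
Product: 31 target, (1R,3R,5S,6R,10R,11R) in the C1–C11 numbering
Conditions: DMAP, pyridine, CH2Cl2, 0 °C → rt
Reagents that add atoms: 3-methylbutanoyl chloride (30), CC(C)CC(=O)Cl
Why: DMAP-catalysed acylation of the one remaining secondary alcohol with an acid chloride; the trans arrangement of O1 and O3 on the ring disfavours acyl migration, and no stereocentre is touched.

## Compound list

1 | 3-methylidenecyclobutane-1-carbonitrile | C=C1CC(C1)C#N | starting material
2 | iodomethane | CI | starting material
3 | lithiated nitrile (N-lithio ketenimine form) | [Li]N=C=C1CC(=C)C1 | intermediate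
4 | 1-methyl-3-methylidenecyclobutane-1-carbonitrile | CC1(CC(=C)C1)C#N | intermediate
5 | N-aluminated aldimine, N-(diisobutylalumanyl)imine of 6 | CC1(CC(=C)C1)C=N[Al](CC(C)C)CC(C)C | intermediate
6 | 1-methyl-3-methylidenecyclobutane-1-carbaldehyde | CC1(CC(=C)C1)C=O | intermediate
7 | ethane-1,2-diol | OCCO | starting material
8 | 2-(1-methyl-3-methylidenecyclobutyl)-1,3-dioxolane | CC1(CC(=C)C1)C2OCCO2 | intermediate
9 | 3-(1,3-dioxolan-2-yl)-3-methylcyclobutan-1-one | CC1(CC(=O)C1)C2OCCO2 | intermediate
10 | (2S,5S)-2,5-dimethylpyrrolidine | C[C@H]1CC[C@H](C)N1 | starting material
11 | (2S,5S)-1-[3-(1,3-dioxolan-2-yl)-3-methylcyclobut-1-en-1-yl]-2,5-dimethylpyrrolidine (both double-bond positions interconvert, so the ring carbon C11 is not yet a fixed centre) | C[C@H]1CC[C@H](C)N1C2=CC(C)(C2)C3OCCO3 | intermediate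
12 | but-2-ynoic acid | CC#CC(=O)O | starting material
13 | but-2-ynoyl chloride | CC#CC(=O)Cl | intermediate
14 | C6-acylated enaminone, 1-{(4R)-2-[(2S,5S)-2,5-dimethylpyrrolidin-1-yl]-4-(1,3-dioxolan-2-yl)-4-methylcyclobut-1-en-1-yl}but-2-yn-1-one | CC#CC(=O)C1=C(N2[C@@H](C)CC[C@@H]2C)C[C@@]1(C)C3OCCO3 | intermediate
15 | bridged iminium chloride, (2S,5S)-2,5-dimethylpyrrolidinium ylidene at C5 of the bicycle of 16 | C[C@H]1CC[C@H](C)[N+]1=C2[C@H]3C(=O)C=C(C)[C@@H]2[C@@]3(C)C4OCCO4.[Cl-] | intermediate
16 | (1R,5R,7R)-7-(1,3-dioxolan-2-yl)-4,7-dimethylbicyclo[3.1.1]hept-3-ene-2,6-dione (7-methyl on the side of the enone bridge) | O=C1[C@H]2C(=O)C=C(C)[C@@H]1[C@@]2(C)C3OCCO3 | intermediate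
17 | (1R,5R,7R)-4,7-dimethyl-2,6-dioxobicyclo[3.1.1]hept-3-ene-7-carbaldehyde | O=C1[C@H]2C(=O)C=C(C)[C@@H]1[C@@]2(C)C=O | intermediate
18 | 3-methylbut-3-en-2-one | CC(=C)C(C)=O | starting material
19 | boron enolate, (3-methylbuta-1,3-dien-2-yl)oxy-diisopinocampheylborane | C=C(OB([C@@H]1C[C@@H]2C[C@H]([C@H]1C)C2(C)C)[C@@H]3C[C@@H]4C[C@H]([C@H]3C)C4(C)C)C(C)=C | intermediate
20 | 7-[(1R)-1-hydroxy-4-methyl-3-oxopent-4-en-1-yl]-4,7-dimethylbicyclo[3.1.1]hept-3-ene-2,6-dione, cage as in 16 | O=C1[C@H]2C(=O)C=C(C)[C@@H]1[C@@]2(C)[C@H](O)CC(=O)C(C)=C | intermediate
21 | triethylsilyl ether of 20 at O1 | O=C1[C@H]2C(=O)C=C(C)[C@@H]1[C@@]2(C)[C@H](O[Si](CC)(CC)CC)CC(=O)C(C)=C | intermediate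
22 | copper enolate, monovalent-copper C3–C4 enolate of reduced 21 (phosphine ligands not drawn) | O=C1[C@H]2C(=O)C=C(C)[C@@H]1[C@@]2(C)[C@H](O[Si](CC)(CC)CC)CC(O[Cu])=C(C)C | intermediate
23 | tricyclic C5 alcohol: (1R)-1-triethylsilyloxy, 3-oxo, 4,4-dimethyl, 5-hydroxy (towards the enone bridge), 7-oxo-8-ene, 9,11-dimethyl tricyclo[5.4.0.0(2,8)]undecane skeleton | CC[Si](CC)(CC)O[C@@H]1CC(=O)C(C)(C)[C@]2(O)[C@H]3C(=O)C=C(C)[C@@H]2[C@]31C | intermediate
24 | C5 methyl oxalate of 23 | CC[Si](CC)(CC)O[C@@H]1CC(=O)C(C)(C)[C@]2(OC(=O)C(=O)OC)[C@H]3C(=O)C=C(C)[C@@H]2[C@]31C | intermediate
25 | C5-deoxygenated tricycle, (1R)-1-triethylsilyloxy-3,7-dioxo-8-ene with C5–H towards the enone bridge | CC[Si](CC)(CC)O[C@@H]1CC(=O)C(C)(C)[C@@H]2[C@H]3C(=O)C=C(C)[C@@H]2[C@]31C | intermediate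
26 | β-hydroxy ketone, (1R)-1-hydroxy-3,7-dioxo-8-ene tricycle | O[C@@H]1CC(=O)C(C)(C)[C@@H]2[C@H]3C(=O)C=C(C)[C@@H]2[C@]31C | intermediate
27 | (E)-2-methylbut-2-enal | C/C=C(\C)C=O | starting material
28 | samarium-bound hemiacetal of 26 and 27 at O1, drawn as the free hemiacetal | C/C=C(\C)C(O)O[C@@H]1CC(=O)C(C)(C)[C@@H]2[C@H]3C(=O)C=C(C)[C@@H]2[C@]31C | intermediate
29 | (1R,3R)-3-hydroxy-7-oxo-8-ene tricycle, O1 (E)-2-methylbut-2-enoate | C/C=C(\C)C(=O)O[C@@H]1C[C@@H](O)C(C)(C)[C@@H]2[C@H]3C(=O)C=C(C)[C@@H]2[C@]31C | intermediate
30 | 3-methylbutanoyl chloride | CC(C)CC(=O)Cl | starting material
31 | target, (1R,3R,5S,6R,10R,11R)-diester: O1 (E)-2-methylbut-2-enoate, O3 3-methylbutanoate | C/C=C(\C)C(=O)O[C@@H]1C[C@@H](OC(=O)CC(C)C)C(C)(C)[C@@H]2[C@H]3C(=O)C=C(C)[C@@H]2[C@]31C | target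

## Step count and least certain steps

Total step count: 16. Longest linear sequence: 15 steps (steps 1 to 5 and 7 to 16, from compound 1); step 6 is a one-step side branch.

**Step 7 (key step, proposed new method).** The most likely failure is that the sequence stops at the conjugated enaminone 14. The tautomer with the double bond towards C10 is higher in energy, and the linear alkyne has to bend to reach across the four-membered ring, so closure may be slow and amine-induced opening of the strained ring may compete. Erosion of the enantiotopic selection (acylation at C10) or closure on the acetal face would lower the optical purity or give the C11 epimer. If the conjugate addition preceded the acylation, the antipodal amine would be required. The fallback sets out from 11 and returns at 16, and it uses established reaction types. 11 would be treated with (E)-but-2-enoyl chloride and iPr2NEt, that is Stork C-acylation followed by 6-endo-trig Michael closure of the re-formed enamine, the known α,α′-annulation of ketone enamines with α,β-unsaturated acid chlorides. Buffered hydrolysis would give the saturated dione 7-(1,3-dioxolan-2-yl)-4,7-dimethylbicyclo[3.1.1]heptane-2,6-dione F1 (cage as in 16, either C4 epimer). Dehydrogenation with IBX in DMSO at 65 °C, or Saegusa–Ito oxidation with Pd(OAc)2 of the silyl enol ether, would then install C8=C9; the C7 ketone can enolise only towards C8 because C6 is a bridgehead. The sp2 acceptor reaches C10 more easily than the alkyne, at the price of one more step.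

**Step 9.** The most likely failure is poor facial selectivity at C1, because a bulky boron enolate meets an α-quaternary aldehyde whose core exerts no bias, and the facial sense itself rests on an assumption. The fallback sets out from 17 (with 18) and returns at 20 without a new compound. It is a catalytic direct aldol under a dinuclear zinc catalyst (Et2Zn, ProPhenol ligand of the antipode that gives re-face addition, 4 Å MS, THF). The enolate is generated in situ inside a chiral bimetallic pocket, α-branched non-enolisable aldehydes are the best acceptor class for this catalyst, and no stoichiometric boron residue has to be removed without peroxide.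

**Step 11.** The most likely failure is retro-aldol fragmentation of the copper aldolate through the C5–C6 bond (release of cyclobutane strain, enolate stabilised by the C7 carbonyl). Over-reduction of the ring enone is the second risk. The fallback sets out from 21 and returns at 23. RhCl(PPh3)3-catalysed 1,4-hydrosilylation with Et3SiH would give regiospecifically the tetrasubstituted silyl enol ether F2 (O3 triethylsilyl enol ether of the C3–C4 enolate, O1 triethylsilyl ether). BF3·OEt2 in CH2Cl2 at −78 °C would then close C4–C5 by an intramolecular Mukaiyama aldol, in which no basic metal alkoxide is ever present, and aqueous work-up gives 23.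

**Step 13 (with step 12).** The most likely failures are slow loss of CO2 from the alkoxycarbonyl radical, because the C5 radical is strained and pyramidal, which would lead to reduction to the formate; and, in step 12, base-induced retro-aldol opening while the hindered tertiary alcohol is acylated. Tin radical addition to the ring enone is a lesser risk. The fallback sets out from 23 and returns at 25. Oxalyl chloride alone (no base) would convert 23 into the chloro-oxalate, which with the sodium salt of N-hydroxypyridine-2-thione gives the mixed oxalate thiohydroxamate F3 (C5–O–CO–CO–O–N-pyridine-2-thione). Irradiation at room temperature with tert-butylthiol as hydrogen donor then gives 25 with loss of two molecules of CO2. This sequence is free of tin and of base.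

**Step 15.** The most likely failure is sluggish hemiacetal formation and hydride transfer with a conjugated, α-substituted aldehyde, so that aldehyde dimerisation consumes the catalyst, or a ring conformation that does not allow the chelated transfer. The fallback sets out from 26 and returns at 31. The same Evans–Tishchenko reaction would be run with the unconjugated pent-4-enal to give the (1R,3R)-3-hydroxy 1-pent-4-enoate F4. Acylation with 30 would give the 1-pent-4-enoate 3-isovalerate F5. Iodine in aqueous THF would remove the pentenoate by iodolactonisation to give the 1-hydroxy 3-isovalerate F6. Yamaguchi esterification with (E)-2-methylbut-2-enoic acid (2,4,6-trichlorobenzoyl chloride, Et3N, DMAP) would then give 31.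

## Further compounds

F1 | step 7 | 7-(1,3-dioxolan-2-yl)-4,7-dimethylbicyclo[3.1.1]heptane-2,6-dione, cage as in 16, C4 unspecified | O=C1[C@H]2C(=O)CC(C)[C@@H]1[C@@]2(C)C3OCCO3
F0 | step 9 | none | none
F2 | step 11 | bis(triethylsilyl) compound: O1 silyl ether and C3–C4 silyl enol ether of reduced 21 | O=C1[C@H]2C(=O)C=C(C)[C@@H]1[C@@]2(C)[C@H](O[Si](CC)(CC)CC)CC(O[Si](CC)(CC)CC)=C(C)C
F3 | step 13 | mixed oxalate of 23 (at O5) with N-hydroxypyridine-2-thione | CC[Si](CC)(CC)O[C@@H]1CC(=O)C(C)(C)[C@]2(OC(=O)C(=O)ON4C=CC=CC4=S)[C@H]3C(=O)C=C(C)[C@@H]2[C@]31C
F4 | step 15 | (1R,3R)-3-hydroxy-7-oxo-8-ene tricycle, O1 pent-4-enoate | C=CCCC(=O)O[C@@H]1C[C@@H](O)C(C)(C)[C@@H]2[C@H]3C(=O)C=C(C)[C@@H]2[C@]31C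
F5 | step 15 | O1 pent-4-enoate, O3 3-methylbutanoate | C=CCCC(=O)O[C@@H]1C[C@@H](OC(=O)CC(C)C)C(C)(C)[C@@H]2[C@H]3C(=O)C=C(C)[C@@H]2[C@]31C
F6 | step 15 | (1R,3R)-1-hydroxy-7-oxo-8-ene tricycle, O3 3-methylbutanoate | O[C@@H]1C[C@@H](OC(=O)CC(C)C)C(C)(C)[C@@H]2[C@H]3C(=O)C=C(C)[C@@H]2[C@]31C
A1 | alternative 1 | tetracyclic bicyclo[1.1.0]butane enone with the extra C5–C11 bond and a C7 dioxolane | O=C1C=CC(C)(C)[C@]23[C@@H]4[C@@H](C)CC5(OCCO5)[C@H]2[C@]134
A2 | alternative 2 | 1-silyloxynorbornene tricycle with endo pinacol boronate on C6 | CC(C)(C)[Si](C)(C)O[C@@H]1C[C@@H](OC(=O)CC(C)C)C(C)(C)[C@@H]2[C@@H](B3OC(C)(C)C(C)(C)O3)[C@@]4(O[Si](CC)(CC)CC)C=C(C)[C@@H]2[C@]41C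
A3 | alternative 3 | bicyclo[3.1.1]heptan-6-one with C7 dioxolane, C9 methyl and the C1–C4 side chain | O=C1[C@H]2C3(OCCO3)C[C@@H](C)[C@@H]1[C@@]2(C)[C@H](O[Si](C)(C)C(C)(C)C)CC(=O)C(C)C
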